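**Plan**

1. Retrosynthesis: (a) the furan C–O bond and the aryl–C3 bond of the benzofuran are cut (Sonogashira coupling and 5-endo-dig annulation) to a 5-ethynyl-dihydropyran and 1-(2,5-dihydroxy-4-iodophenyl)ethanone; (b) the C5–alkyne bond is cut back to a C5–H enol ether; (c) the pyran C2–C3 bond is cut while one hydrogen of C4 is returned to C2, which unfolds the ring into an achiral 5-(aryl-methoxy)penta-2,4-dienal; (d) its O–CH2Ar bond is cut to potassium glutaconate (ring-opened pyridine) and a vanillyl bromide.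
2. Enabling feature: in the pyran ring C2–H is benzylic to the electron-rich guaiacyl ring and alpha to O1, C4 is a bare CH2 placed 1,5 to it across the cis O1–C6=C5 enol ether, and C3 carries a carbon at the aldehyde level (the CH2OAc carbon). C2–H can therefore deliver hydride to C4 of a C3=C4 enal, and the resulting C3 enol closes onto the C2 oxocarbenium in a redox-neutral isomerisation.
3. Forward order: O-alkylation of glutaconate; the pyran ring by hydride shift and ring closure; reduction, acetylation, C5 iodination and alkynylation; last the furan ring of the benzofuran.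
4. Stereochemistry: C2 and C3 both arise in the ring closure. The absolute sense comes from a chiral Brønsted acid (ion-paired oxocarbenium), the trans relation from the half-chair closure and enol equilibration; no later step touches either centre.

Key step: step 5

Assumption: potassium glutaconate is bought (it is the product of pyridine–SO3 and KOH), and the chiral acid is defined as the enantiomer that gives the (2R,3R) sense in step 5; the first run shows which one this is.

Step 1
Reactants: 1 vanillin (4-hydroxy-3-methoxybenzaldehyde)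
Product: 2 3-methoxy-4-(triisopropylsilyloxy)benzaldehyde
Conditions: TIPSCl, imidazole, DMF, rt
Reagents that add atoms: triisopropylsilyl chloride, CC(C)[Si](Cl)(C(C)C)C(C)C
Why: Imidazole-promoted O-silylation of the phenol gives a bulky aryl silyl ether that should survive hydride, bromide, mild acid and Pd/Cu conditions while keeping the ring electron-rich.

Step 2
Reactants: 2 3-methoxy-4-(triisopropylsilyloxy)benzaldehyde
Product: 3 [3-methoxy-4-(triisopropylsilyloxy)phenyl]methanol
Conditions: NaBH4, THF/MeOH, 0 °C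
Reagents that add atoms: none
Why: Borohydride reduction of the aryl aldehyde to the benzylic alcohol leaves the silyl ether untouched.

Step 3
Reactants: 3 [3-methoxy-4-(triisopropylsilyloxy)phenyl]methanol
Product: 4 4-(bromomethyl)-2-methoxy-1-(triisopropylsilyloxy)benzene
Conditions: CBr4, PPh3, CH2Cl2, 0 °C; used at once
Reagents that add atoms: carbon tetrabromide, BrC(Br)(Br)Br
Why: Appel bromination under neutral conditions converts the benzylic alcohol into the bromide without acid that would ionise this electron-rich benzylic position.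

Step 4
Reactants: 4 4-(bromomethyl)-2-methoxy-1-(triisopropylsilyloxy)benzene; 5 potassium glutaconate (potassium (1E,3E)-5-oxopenta-1,3-dien-1-olate)
Product: 6 (2E,4E)-5-{[3-methoxy-4-(triisopropylsilyloxy)phenyl]methoxy}penta-2,4-dienal
Conditions: 18-crown-6 (cat.), DMF, 0 °C to rt, dark
Reagents that add atoms: none
Why: Williamson-type O-alkylation of the glutaconaldehyde enolate, a vinylogous carboxylate, by the SN1-like benzylic bromide in a dipolar aprotic solvent should give the all-trans enol ether, since C-alkylation would break the dienolate conjugation.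

Step 5
Reactants: 6 (2E,4E)-5-{[3-methoxy-4-(triisopropylsilyloxy)phenyl]methoxy}penta-2,4-dienal
Product: 10 [(2R,3S)-2-[3-methoxy-4-(triisopropylsilyloxy)phenyl]-3,4-dihydro-2H-pyran-3-yl]methanol, via 4Z-dienal 7 (not isolated), via oxocarbenium-enol cation 8 (not isolated), via trans-aldehyde 9 (not isolated)
Conditions: 3,3'-bis(2,4,6-triisopropylphenyl)-1,1'-binaphthyl-2,2'-diyl N-triflylphosphoramide (10 mol %) of the appropriate hand, PhMe, 5 Å MS, 50 °C; then Et3N; NaBH4, MeOH, 0 °C
Reagents that add atoms: none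
Why: Proposed new method: the chiral acid protonates the vinylogous-formate carbonyl of 6, the delocalised cation relaxes to the 4Z form 7, the hydridic benzylic C2–H (alpha to O1, para to the silyloxy group) shifts 1,5 to C4, the enal beta carbon, to give the oxocarbenium–enol ion 8, and the enol carbon C3 then adds to C2; the closest known reaction type is the acid-catalysed 1,5-hydride transfer/cyclisation of benzyl ethers that carry an enal or alkylidene malonate acceptor (internal redox, tert-amino-effect type), known for alkyl and aryl tethers but not for an O-vinyl tether inside a push–pull dienal. The pyran ring closes 6-endo-trig at the C2=O1 oxocarbenium with the enol double bond exocyclic (6-enolexo). C2 is controlled by the chiral phosphoramide anion, which is hydrogen-bonded to the enol OH and ion-paired with the oxocarbenium and so fixes the face of C2 that C3 attacks; C3 is controlled by C2 through a half-chair transition state with the aryl group pseudo-equatorial, and the acid in any case equilibrates C3 to the trans aldehyde 9 through the enol. The step needs the hydride shift to outrun heterolysis of the benzylic C2–O1 bond and the closure to occur at C3 only: the para-silyloxy group makes C2–H hydridic and stabilises the oxocarbenium, the cis O1–C6=C5 unit holds that C–H over C4 as the only acceptor within reach, and C3 is the only nucleophilic carbon that can reach C2 in a six-membered ring. Reduction in the same flask removes the beta-alkoxy aldehyde before it can epimerise or open by retro-oxa-Michael elimination.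

Step 6
Reactants: 10 [(2R,3S)-2-[3-methoxy-4-(triisopropylsilyloxy)phenyl]-3,4-dihydro-2H-pyran-3-yl]methanol
Product: 11 [(2R,3S)-2-[3-methoxy-4-(triisopropylsilyloxy)phenyl]-3,4-dihydro-2H-pyran-3-yl]methyl acetate
Conditions: Ac2O, pyridine, 4-(dimethylamino)pyridine (cat.), CH2Cl2, 0 °C
Reagents that add atoms: acetic anhydride, CC(=O)OC(C)=O
Why: Nucleophile-catalysed acetylation of the primary alcohol in a basic medium keeps the acid-labile enol ether intact and removes the hydroxyl that could add to it.

Step 7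
Reactants: 11 [(2R,3S)-2-[3-methoxy-4-(triisopropylsilyloxy)phenyl]-3,4-dihydro-2H-pyran-3-yl]methyl acetate
Product: 12 [(2R,3S)-5-iodo-2-[3-methoxy-4-(triisopropylsilyloxy)phenyl]-3,4-dihydro-2H-pyran-3-yl]methyl acetate
Conditions: NIS (1.05 equiv), AgNO3 (20 mol %), MeCN, 70 °C
Reagents that add atoms: N-iodosuccinimide, O=C1CCC(=O)N1I
Why: Electrophilic iodination of the enol ether at its beta carbon C5 and loss of the C5 proton from the iodo-oxocarbenium ion (the NIS/AgNO3 2-iodoglycal protocol) should be faster than iodination of the silyloxy-anisole ring and involves neither stereocentre.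

Step 8
Reactants: 12 [(2R,3S)-5-iodo-2-[3-methoxy-4-(triisopropylsilyloxy)phenyl]-3,4-dihydro-2H-pyran-3-yl]methyl acetate; 13 ethynyltrimethylsilane
Product: 14 [(2R,3S)-2-[3-methoxy-4-(triisopropylsilyloxy)phenyl]-5-[(trimethylsilyl)ethynyl]-3,4-dihydro-2H-pyran-3-yl]methyl acetate
Conditions: PdCl2(PPh3)2 (5 mol %), CuI (10 mol %), Et3N, THF, rt
Reagents that add atoms: none
Why: Sonogashira coupling of the alkenyl iodide with the terminal alkyne, precedented for 2-iodoglycals, proceeds with retention of the ring double bond under non-acidic conditions.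

Step 9
Reactants: 14 [(2R,3S)-2-[3-methoxy-4-(triisopropylsilyloxy)phenyl]-5-[(trimethylsilyl)ethynyl]-3,4-dihydro-2H-pyran-3-yl]methyl acetate
Product: 15 [(2R,3S)-5-ethynyl-2-(4-hydroxy-3-methoxyphenyl)-3,4-dihydro-2H-pyran-3-yl]methyl acetate
Conditions: Bu4NF, AcOH, THF, 0 °C
Reagents that add atoms: none
Why: Fluoride-mediated desilylation cleaves both the alkynyl C–Si and the aryl O–Si bond, while acetic acid buffers the phenoxide so that the primary acetate should neither migrate nor hydrolyse.

Step 10
Reactants: 16 1-(2,5-dimethoxyphenyl)ethanone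
Product: 17 1-(4-iodo-2,5-dimethoxyphenyl)ethanone
Conditions: NIS, CF3CO2H (cat.), MeCN, rt
Reagents that add atoms: N-iodosuccinimide, O=C1CCC(=O)N1I
Why: Electrophilic aromatic iodination should go to C4, ortho to the 5-methoxy group that is not conjugated to the carbonyl and less hindered than C6, as in the halogenation of 2,5-dimethoxybenzaldehyde.

Step 11
Reactants: 17 1-(4-iodo-2,5-dimethoxyphenyl)ethanone
Product: 18 1-(2,5-dihydroxy-4-iodophenyl)ethanone
Conditions: BBr3, CH2Cl2, −78 °C to rt; H2O
Reagents that add atoms: none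
Why: Lewis-acid demethylation of both aryl methyl ethers with BBr3 leaves the aryl iodide and the ketone unchanged.

Step 12
Reactants: 15 [(2R,3S)-5-ethynyl-2-(4-hydroxy-3-methoxyphenyl)-3,4-dihydro-2H-pyran-3-yl]methyl acetate; 18 1-(2,5-dihydroxy-4-iodophenyl)ethanone
Product: 20 propolis-benzofuran A, via alkynylphenol 19 (not isolated)
Conditions: PdCl2(PPh3)2 (5 mol %), CuI (10 mol %), Et3N, DMF, 60 °C, degassed
Reagents that add atoms: none
Why: Sonogashira coupling at the C–I bond gives the ortho-alkynylphenol 19, whose adjacent hydroxyl adds 5-endo-dig to the metal-activated alkyne (Castro–Stephens-type benzofuran annulation), the other hydroxyl being hydrogen-bonded to the acetyl group and out of reach.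

**Compound list**

1 | vanillin (4-hydroxy-3-methoxybenzaldehyde) | COc1cc(C=O)ccc1O | starting material
2 | 3-methoxy-4-(triisopropylsilyloxy)benzaldehyde | COc1cc(C=O)ccc1O[Si](C(C)C)(C(C)C)C(C)C | intermediate
3 | [3-methoxy-4-(triisopropylsilyloxy)phenyl]methanol | COc1cc(CO)ccc1O[Si](C(C)C)(C(C)C)C(C)C | intermediate
4 | 4-(bromomethyl)-2-methoxy-1-(triisopropylsilyloxy)benzene | COc1cc(CBr)ccc1O[Si](C(C)C)(C(C)C)C(C)C | intermediate
5 | potassium glutaconate (potassium (1E,3E)-5-oxopenta-1,3-dien-1-olate) | [K+].[O-]/C=C/C=C/C=O | starting material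
6 | (2E,4E)-5-{[3-methoxy-4-(triisopropylsilyloxy)phenyl]methoxy}penta-2,4-dienal | O=C/C=C/C=C/OCc1ccc(O[Si](C(C)C)(C(C)C)C(C)C)c(OC)c1 | intermediate
7 | (2E,4Z)-5-{[3-methoxy-4-(triisopropylsilyloxy)phenyl]methoxy}penta-2,4-dienal | O=C/C=C/C=C\OCc1ccc(O[Si](C(C)C)(C(C)C)C(C)C)c(OC)c1 | intermediate (not isolated)
8 | (Z)-(5-hydroxypenta-1,4-dien-1-yl)[3-methoxy-4-(triisopropylsilyloxy)benzylidene]oxonium, the oxocarbenium–enol cation paired with the phosphoramide anion | OC=CC/C=C\[O+]=Cc1ccc(O[Si](C(C)C)(C(C)C)C(C)C)c(OC)c1 | intermediate (not isolated)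
9 | (2R,3R)-2-[3-methoxy-4-(triisopropylsilyloxy)phenyl]-3,4-dihydro-2H-pyran-3-carbaldehyde | COc1cc([C@@H]2OC=CC[C@H]2C=O)ccc1O[Si](C(C)C)(C(C)C)C(C)C | intermediate (not isolated)
10 | [(2R,3S)-2-[3-methoxy-4-(triisopropylsilyloxy)phenyl]-3,4-dihydro-2H-pyran-3-yl]methanol | COc1cc([C@@H]2OC=CC[C@H]2CO)ccc1O[Si](C(C)C)(C(C)C)C(C)C | intermediate
11 | [(2R,3S)-2-[3-methoxy-4-(triisopropylsilyloxy)phenyl]-3,4-dihydro-2H-pyran-3-yl]methyl acetate | COc1cc([C@@H]2OC=CC[C@H]2COC(C)=O)ccc1O[Si](C(C)C)(C(C)C)C(C)C | intermediate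
12 | [(2R,3S)-5-iodo-2-[3-methoxy-4-(triisopropylsilyloxy)phenyl]-3,4-dihydro-2H-pyran-3-yl]methyl acetate | COc1cc([C@@H]2OC=C(I)C[C@H]2COC(C)=O)ccc1O[Si](C(C)C)(C(C)C)C(C)C | intermediate
13 | ethynyltrimethylsilane | C#C[Si](C)(C)C | starting material
14 | [(2R,3S)-2-[3-methoxy-4-(triisopropylsilyloxy)phenyl]-5-[(trimethylsilyl)ethynyl]-3,4-dihydro-2H-pyran-3-yl]methyl acetate | COc1cc([C@@H]2OC=C(C#C[Si](C)(C)C)C[C@H]2COC(C)=O)ccc1O[Si](C(C)C)(C(C)C)C(C)C | intermediate
15 | [(2R,3S)-5-ethynyl-2-(4-hydroxy-3-methoxyphenyl)-3,4-dihydro-2H-pyran-3-yl]methyl acetate | COc1cc([C@@H]2OC=C(C#C)C[C@H]2COC(C)=O)ccc1O | intermediate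
16 | 1-(2,5-dimethoxyphenyl)ethanone | CC(=O)c1cc(OC)ccc1OC | starting material
17 | 1-(4-iodo-2,5-dimethoxyphenyl)ethanone | CC(=O)c1cc(OC)c(I)cc1OC | intermediate
18 | 1-(2,5-dihydroxy-4-iodophenyl)ethanone | CC(=O)c1cc(O)c(I)cc1O | intermediate
19 | [(2R,3S)-5-[(4-acetyl-2,5-dihydroxyphenyl)ethynyl]-2-(4-hydroxy-3-methoxyphenyl)-3,4-dihydro-2H-pyran-3-yl]methyl acetate | COc1cc([C@@H]2OC=C(C#Cc3cc(O)c(C(C)=O)cc3O)C[C@H]2COC(C)=O)ccc1O | intermediate (not isolated)
20 | propolis-benzofuran A, [(2R,3S)-5-(6-acetyl-5-hydroxy-1-benzofuran-2-yl)-2-(4-hydroxy-3-methoxyphenyl)-3,4-dihydro-2H-pyran-3-yl]methyl acetate | COc1cc([C@@H]2OC=C(c3cc4cc(O)c(C(C)=O)cc4o3)C[C@H]2COC(C)=O)ccc1O | target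

**Step count**

Total steps: 12. Longest linear sequence: 10 (steps 1–9 and 12).

**Steps most likely to fail**

Step 5. The hydride shift may be slower than acid-induced heterolysis of the benzylic C–O bond or than acid attack on the product enol ether. The 4Z geometry may not be populated, and the ion pair may give poor facial selectivity at C2. Secondary-amine catalysis is not an alternative, since amines displace the alkoxy group of a 5-alkoxydienal. The fallback uses known chemistry, sets out from aldehyde 2 and returns at acetate 11. An Evans syn-aldol reaction of 2 with the boron enolate (Bu2BOTf, i-Pr2NEt, CH2Cl2, −78 °C) of (R)-4-benzyl-3-(hex-5-enoyl)oxazolidin-2-one F1, itself made from (R)-4-benzyloxazolidin-2-one, n-BuLi and hex-5-enoyl chloride, should give the syn-aldol imide F2; the syn relation maps onto the trans ring and the (R)-auxiliary gives the required absolute sense. LiBH4 (THF, MeOH, 0 °C) removes the auxiliary to give the 1,3-diol F3. AcCl and 2,4,6-collidine (CH2Cl2, −78 °C) acetylate only the primary hydroxyl to give the hydroxy acetate F4. OsO4 (cat.), NaIO4 and 2,6-lutidine (dioxane/H2O) cleave the terminal alkene, and the aldehyde closes on the benzylic hydroxyl to give the lactol F5. MsCl and Et3N (CH2Cl2, 0 °C to rt) dehydrate the lactol to enol ether 11.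

Step 7. Iodination may stray to the electron-rich arene, or the iodo-oxocarbenium ion may be captured by nitrate or succinimide and fail to lose the C5 proton. The fallback brings in the alkyne carbon as a formyl group instead of a halide; it sets out from acetate 11 and returns at enyne 15. Vilsmeier–Haack formylation (POCl3, DMF, 0 °C to rt; aqueous NaOAc) at the enol ether beta carbon should give the 5-formyl acetate F6. Ohira–Bestmann homologation (dimethyl (1-diazo-2-oxopropyl)phosphonate, K2CO3, MeOH, rt) converts the aldehyde into the terminal alkyne, and the acetate is lost by methanolysis, to give the enyne alcohol F7. Ac2O and pyridine restore the acetate to give the silyl-protected enyne acetate F8. Bu4NF and AcOH (THF, 0 °C) remove the aryl silyl group to give 15.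

Step 4. The ambident dienolate may be alkylated on carbon (C2 or C4), or the reactive benzylic bromide may be lost to solvolysis. The fallback builds the dienal from the alcohol by olefination; it sets out from alcohol 3 and returns at dienal 6. Conjugate addition of 3 to ethyl propiolate (N-methylmorpholine (cat.), CH2Cl2, rt) should give the (E)-3-alkoxyacrylate F9. (i-Bu)2AlH (CH2Cl2, −78 °C) reduces the ester to the allylic alcohol F10. MnO2 (CH2Cl2, rt) oxidises it to the 3-alkoxyacrolein F11. Wittig reaction with (triphenylphosphoranylidene)acetaldehyde (PhMe, 70 °C) adds the remaining two carbons as the E-enal to give 6.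

**Further compounds**

F1 | step 5 | (R)-4-benzyl-3-(hex-5-enoyl)oxazolidin-2-one | C=CCCCC(=O)N1C(=O)OC[C@H]1Cc1ccccc1
F2 | step 5 | (R)-4-benzyl-3-{(2R,3R)-2-(but-3-en-1-yl)-3-hydroxy-3-[3-methoxy-4-(triisopropylsilyloxy)phenyl]propanoyl}oxazolidin-2-one | COc1cc([C@H](O)[C@H](C(=O)N2C(=O)OC[C@H]2Cc2ccccc2)CCC=C)ccc1O[Si](C(C)C)(C(C)C)C(C)C
F3 | step 5 | (1R,2S)-2-(but-3-en-1-yl)-1-[3-methoxy-4-(triisopropylsilyloxy)phenyl]propane-1,3-diol | COc1cc([C@H](O)[C@H](CO)CCC=C)ccc1O[Si](C(C)C)(C(C)C)C(C)C
F4 | step 5 | (S)-2-{(R)-hydroxy[3-methoxy-4-(triisopropylsilyloxy)phenyl]methyl}hex-5-en-1-yl acetate | COc1cc([C@H](O)[C@H](COC(C)=O)CCC=C)ccc1O[Si](C(C)C)(C(C)C)C(C)C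
F5 | step 5 | [(2R,3S)-6-hydroxy-2-[3-methoxy-4-(triisopropylsilyloxy)phenyl]tetrahydro-2H-pyran-3-yl]methyl acetate (anomeric mixture) | COc1cc([C@@H]2OC(O)CC[C@H]2COC(C)=O)ccc1O[Si](C(C)C)(C(C)C)C(C)C
F6 | step 7 | [(2R,3S)-5-formyl-2-[3-methoxy-4-(triisopropylsilyloxy)phenyl]-3,4-dihydro-2H-pyran-3-yl]methyl acetate | COc1cc([C@@H]2OC=C(C=O)C[C@H]2COC(C)=O)ccc1O[Si](C(C)C)(C(C)C)C(C)C
F7 | step 7 | [(2R,3S)-5-ethynyl-2-[3-methoxy-4-(triisopropylsilyloxy)phenyl]-3,4-dihydro-2H-pyran-3-yl]methanol | COc1cc([C@@H]2OC=C(C#C)C[C@H]2CO)ccc1O[Si](C(C)C)(C(C)C)C(C)C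
F8 | step 7 | [(2R,3S)-5-ethynyl-2-[3-methoxy-4-(triisopropylsilyloxy)phenyl]-3,4-dihydro-2H-pyran-3-yl]methyl acetate | COc1cc([C@@H]2OC=C(C#C)C[C@H]2COC(C)=O)ccc1O[Si](C(C)C)(C(C)C)C(C)C
F9 | step 4 | ethyl (E)-3-{[3-methoxy-4-(triisopropylsilyloxy)phenyl]methoxy}acrylate | CCOC(=O)/C=C/OCc1ccc(O[Si](C(C)C)(C(C)C)C(C)C)c(OC)c1
F10 | step 4 | (E)-3-{[3-methoxy-4-(triisopropylsilyloxy)phenyl]methoxy}prop-2-en-1-ol | OC/C=C/OCc1ccc(O[Si](C(C)C)(C(C)C)C(C)C)c(OC)c1
F11 | step 4 | (E)-3-{[3-methoxy-4-(triisopropylsilyloxy)phenyl]methoxy}acrylaldehyde | O=C/C=C/OCc1ccc(O[Si](C(C)C)(C(C)C)C(C)C)c(OC)c1
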